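The benzene ring (C4a, C5, C6, C7, C8, C8a) is cut at C4a–C8a and C5–C6, which also opens the carbocycle C1–C4. Three features allow this. C6–C7–C19 maps onto a malonic ester. C8 maps onto the carbonyl carbon of an aldehyde condensed with that ester. C1–C4 is a four-atom tether whose stereocentres lie outside the reacting atoms. In one operation, an intramolecular Diels–Alder reaction and loss of benzyl alcohol turn an open chain into the fully substituted tetralin. The precursor is an acyclic dienyl silyl ketene acetal (C8a=C8–C7=C6) tethered to an ynal (C4a≡C5–CHO). It already carries C1, C4, C11 and C15. The formyl group is later exchanged for the C5 hydroxyl.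

Key step: step 19

**Atom labels (used for all intermediates).** In the tetralin, C1 carries the side chain, C4 the methyl C20, C5 and C6 the hydroxyls, and C7 the carboxyl C19. The side chain is C11 (methine), C12–C14, C15 (methyl C17), C16 (CH2OH) and C18 (CH2OAc).

**Design remarks.**
- (a) The acyl activator on C5 is a spectator that never reaches the target, and it is chosen as formyl. An enolisable acyl group such as acetyl would be silylated by R3SiOTf/amine in competition with the alkylidene malonate. CHO has no α-hydrogen, activates the alkyne more strongly, and is the best substrate for the later aryl-to-oxygen migration.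
- (b) Dibenzyl malonate is used. Whichever oxygen substituent leaves C6 on aromatisation, the product (OTBS, OH or OBn at C6) still ends at the target, and the C19 ester falls by hydrogenolysis.
- (c) Because of (b), the C18 acetate can be installed early and C16 can be carried as a benzyl ether, so no late saponification or catechol protection is needed.

**Assumption.** (R)-Citronellal 1 and bromo alcohol 12 are used in their enantiopure commercial grades.

Step 1
Reactants: 1 (R)-citronellal
Product: 2 (6R)-8,8-dibromo-2,6-dimethyloct-2-ene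
Conditions: (PhO)3P, Br2, CH2Cl2, −60 °C; then Et3N, 1, −60 °C → rt
Reagents that add atoms: bromine, BrBr
Why: Deoxygenative gem-dibromination of an enolisable aliphatic aldehyde with a preformed bromophosphorane (Appel-type carbonyl activation) is known chemistry, leaves no free bromine for the trisubstituted alkene, and does not touch C4, which comes from the chiral pool.

Step 2
Reactants: 2 (6R)-8,8-dibromo-2,6-dimethyloct-2-ene
Product: 4 (3R)-3,7-dimethyloct-6-en-1-yne, via lithium acetylide 3 (not isolated)
Conditions: LiN(iPr)2 (3.3 equiv), THF, −78 → 0 °C; H2O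
Reagents that add atoms: lithium diisopropylamide, [Li]N(C(C)C)C(C)C (lithium appears in 3 only)
Why: Double dehydrobromination of a 1,1-dibromide ends at the acetylide, which resists propargyl–allene isomerisation at low temperature, so C4 next to the new C4a≡C5 bond should keep its configuration.

Step 3
Reactants: 4 (3R)-3,7-dimethyloct-6-en-1-yne; 5 triethyl orthoformate
Product: 7 (4R)-1,1-diethoxy-4,8-dimethylnon-7-en-2-yne, via alkynylmagnesium bromide 6 (not isolated)
Conditions: EtMgBr, THF, 0 → 40 °C; 5, toluene, 95 °C; aq NH4Cl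
Reagents that add atoms: ethylmagnesium bromide, CC[Mg]Br (MgBr appears in 6 only)
Why: In a Bodroux–Chichibabin reaction the alkynyl Grignard reagent displaces one ethoxide of the orthoformate and stops at the base-stable acetal, which masks the future formyl activator in one step.

Step 4
Reactants: 7 (4R)-1,1-diethoxy-4,8-dimethylnon-7-en-2-yne
Product: 8 (4R)-7,7-diethoxy-4-methylhept-5-ynal
Conditions: O3 (1 equiv, Sudan Red 7B end point), CH2Cl2, −78 °C; Me2S, → rt
Reagents that add atoms: ozone, [O-][O+]=O
Why: Ozonolysis with one equivalent of ozone selects the electron-rich trisubstituted alkene over the hindered, acetal-deactivated alkyne and unveils C1 as an aldehyde.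

Step 5
Reactants: 8 (4R)-7,7-diethoxy-4-methylhept-5-ynal; 9 dimethyl (2-oxopropyl)phosphonate
Product: 10 (3E,7R)-10,10-diethoxy-7-methyldec-3-en-8-yn-2-one
Conditions: LiCl, DBU, MeCN, 0 °C → rt
Reagents that add atoms: none
Why: Horner–Wadsworth–Emmons olefination under Masamune–Roush conditions gives the E-enone (C1=C8a) with a base too mild for aldol self-condensation of the unbranched aldehyde.

Step 6
Reactants: 10 (3E,7R)-10,10-diethoxy-7-methyldec-3-en-8-yn-2-one
Product: 11 (2S,3E,7R)-10,10-diethoxy-7-methyldec-3-en-8-yn-2-ol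
Conditions: (R)-2-methyl-CBS-oxazaborolidine (20 mol %), catecholborane, toluene, −78 °C; MeOH, aq work-up
Reagents that add atoms: none
Why: In the Corey–Bakshi–Shibata reduction the (R)-oxazaborolidine treats the alkenyl arm as the large group and the methyl as the small one and so delivers hydride to give the (S)-carbinol, while catecholborane at −78 °C does not hydroborate the alkyne.

Step 7
Reactants: 12 (2R)-3-bromo-2-methylpropan-1-ol
Product: 13 {[(2R)-3-bromo-2-methylpropoxy]methyl}benzene
Conditions: BnOC(=NH)CCl3, TfOH (cat.), cyclohexane–CH2Cl2, 0 °C → rt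
Reagents that add atoms: benzyl 2,2,2-trichloroacetimidate, N=C(OCc1ccccc1)C(Cl)(Cl)Cl
Why: Acid-catalysed imidate benzylation avoids the alkoxide that could close an oxetane, and C15 is taken unchanged from the chiral pool.

Step 8
Reactants: 13 {[(2R)-3-bromo-2-methylpropoxy]methyl}benzene; 14 pent-4-en-1-ylmagnesium bromide
Product: 15 ({[(2S)-2-methyloct-7-en-1-yl]oxy}methyl)benzene
Conditions: Li2CuCl4 (3 mol %), THF, −10 °C → rt
Reagents that add atoms: none
Why: Copper-catalysed Grignard–alkyl bromide cross-coupling (Kochi type) forms C13–C14 at a primary carbon, so the neighbouring stereocentre C15 is not involved (the descriptor changes only through priorities).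

Step 9
Reactants: 15 ({[(2S)-2-methyloct-7-en-1-yl]oxy}methyl)benzene
Product: 16 (6S)-7-(benzyloxy)-6-methylheptanoic acid
Conditions: OsO4 (1 mol %), KHSO5 (as Oxone, 4 equiv), DMF, rt
Reagents that add atoms: potassium peroxymonosulfate, [K+].[O-]S(=O)(=O)OO; osmium tetroxide, O=[Os](=O)(=O)=O
Why: OsO4-catalysed oxidative cleavage with peroxymonosulfate takes a terminal alkene directly to the carboxylic acid (C18) and tolerates a benzyl ether.

Step 10
Reactants: 11 (2S,3E,7R)-10,10-diethoxy-7-methyldec-3-en-8-yn-2-ol; 16 (6S)-7-(benzyloxy)-6-methylheptanoic acid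
Product: 17 (2S,3E,7R)-10,10-diethoxy-7-methyldec-3-en-8-yn-2-yl (6S)-7-(benzyloxy)-6-methylheptanoate
Conditions: DCC, DMAP (cat.), CH2Cl2, 0 °C → rt
Reagents that add atoms: none
Why: Steglich esterification joins the two halves without breaking the carbinol C–O bond, so the (S)-centre that will steer the rearrangement is retained.

Step 11
Reactants: 17 (2S,3E,7R)-10,10-diethoxy-7-methyldec-3-en-8-yn-2-yl (6S)-7-(benzyloxy)-6-methylheptanoate
Product: 20 (2S,3R,6R)-2-[(4S)-5-(benzyloxy)-4-methylpentyl]-9,9-diethoxy-6-methyl-3-[(1E)-prop-1-enyl]non-7-ynoic acid, via TBS ketene acetal 18 (not isolated), via TBS ester 19 (not isolated)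
Conditions: LiN(iPr)2, THF–DMPU (55:45), −78 °C; TBSCl; → rt, then 50 °C; AcOH–THF–H2O, rt
Reagents that add atoms: tert-butyldimethylsilyl chloride, CC(C)(C)[Si](C)(C)Cl (silyl group appears in 18 and 19 only)
Why: In this Ireland–Claisen rearrangement, enolisation in THF–DMPU fixes Z(O) geometry (C12 cis to OSi in 18), and the chair transition state with the carbinol methyl equatorial passes the (S)-chirality suprafacially across the E-alkene, which forms C11–C1, sets both centres syn in the absolute sense of the target, and leaves an E-propenyl group on C1.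

Step 12
Reactants: 20 Claisen acid
Product: 21 (2S,3R,6R)-2-[(4S)-5-(benzyloxy)-4-methylpentyl]-9,9-diethoxy-6-methyl-3-[(1E)-prop-1-enyl]non-7-yn-1-ol
Conditions: LiAlH4, Et2O, 0 °C → rt; H2O, aq NaOH
Reagents that add atoms: none
Why: Hydride reduction of the carboxylic acid gives the C18 alcohol, while the isolated alkene, the alkyne (no free propargylic hydroxyl) and the acetal are inert at this temperature.

Step 13
Reactants: 21 primary alcohol
Product: 22 (2S,3R,6R)-2-[(4S)-5-(benzyloxy)-4-methylpentyl]-9,9-diethoxy-6-methyl-3-[(1E)-prop-1-enyl]non-7-yn-1-yl acetate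
Conditions: Ac2O, pyridine, DMAP (cat.), CH2Cl2, 0 °C → rt
Reagents that add atoms: acetic anhydride, CC(=O)OC(C)=O
Why: DMAP-catalysed acetylation installs the C18 acetate of the target now, so C18–OH and C16–OH never have to be told apart later.

Step 14
Reactants: 22 propenyl acetate
Product: 23 (2S,3S,6R)-2-[(4S)-5-(benzyloxy)-4-methylpentyl]-9,9-diethoxy-3-formyl-6-methylnon-7-yn-1-yl acetate
Conditions: OsO4 (2 mol %), NaIO4, 2,6-lutidine, dioxane–H2O (3:1), rt
Reagents that add atoms: osmium tetroxide, O=[Os](=O)(=O)=O; sodium periodate, [Na+].[O-]I(=O)(=O)=O (oxygen of the new formyl group)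
Why: Lemieux–Johnson cleavage removes the chirality-relay carbons as acetaldehyde and leaves C8a as an aldehyde, the hindered alkyne is not osmylated, and the lutidine buffer protects C1 from epimerisation.

Step 15
Reactants: 23 C8a aldehyde; 24 (methoxymethyl)triphenylphosphonium chloride
Product: 26 (2S,3R,6R)-2-[(4S)-5-(benzyloxy)-4-methylpentyl]-9,9-diethoxy-6-methyl-3-(2-oxoethyl)non-7-yn-1-yl acetate, via methyl enol ether 25 (not isolated)
Conditions: 24 (1.4 equiv), KN(SiMe3)2 (1.3 equiv), THF, −78 → 0 °C; then 1 M HCl, THF, 0 °C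
Reagents that add atoms: water, O
Why: Wittig methoxymethylenation followed by enol ether hydrolysis adds C8 as an aldehyde, the base-deficient ylide should spare the acetate and C1 at low temperature, and dilute acid hydrolyses the enol ether far faster than the propargylic acetal, whose oxocarbenium ion is destabilised by the alkyne.

Step 16
Reactants: 26 C8 aldehyde; 27 dibenzyl malonate
Product: 28 dibenzyl 2-{(3R,6R)-3-[(2S,6S)-1-(acetyloxy)-7-(benzyloxy)-6-methylheptan-2-yl]-9,9-diethoxy-6-methylnon-7-yn-1-ylidene}propanedioate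
Conditions: piperidine (10 mol %), AcOH (10 mol %), 4 Å MS, toluene, rt → 50 °C
Reagents that add atoms: none
Why: Knoevenagel condensation forms C8=C7 and brings in C6, C7 and C19, and any isomerisation to the β,γ-unsaturated malonate is harmless because both isomers give the same dienolate in step 18.

Step 17
Reactants: 28 alkylidene malonate acetal
Product: 29 dibenzyl 2-{(3R,6R)-3-[(2S,6S)-1-(acetyloxy)-7-(benzyloxy)-6-methylheptan-2-yl]-6-methyl-9-oxonon-7-yn-1-ylidene}propanedioate
Conditions: CF3CO2H–H2O (1:1), CHCl3, 0 °C → rt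
Reagents that add atoms: water, O
Why: Acid hydrolysis of the propargylic acetal releases the ynal, and the acetate, benzyl ether, benzyl esters and alkylidene malonate all tolerate aqueous acid.

Step 18
Reactants: 29 alkylidene malonate ynal
Product: 30 benzyl (3E,5R,8R)-5-[(2S,6S)-1-(acetyloxy)-7-(benzyloxy)-6-methylheptan-2-yl]-2-{(benzyloxy)[(tert-butyldimethylsilyl)oxy]methylidene}-8-methyl-11-oxoundec-3-en-9-ynoate (either geometry at C7=C6)
Conditions: TBSOTf (1.1 equiv), iPr2NEt (2 equiv), CH2Cl2 (0.02 M), −78 → −20 °C; pentane, cold aq NaHCO3; used at once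
Reagents that add atoms: tert-butyldimethylsilyl triflate, CC(C)(C)[Si](C)(C)OS(=O)(=O)C(F)(F)F
Why: In this soft enolisation, O-silylation of one malonate carbonyl acidifies the γ-hydrogens at C8a, and the hindered amine removes one of them to give the vinylogous silyl ketene acetal with E geometry at C8a=C8 (the branched C1 avoids the inside position), while the formyl group has no α-hydrogen and cannot compete.

Step 19
Reactants: 30 dienyl silyl ketene acetal ynal
Product: 32 benzyl (5R,8S)-8-[(2S,6S)-1-(acetyloxy)-7-(benzyloxy)-6-methylheptan-2-yl]-3-[(tert-butyldimethylsilyl)oxy]-4-formyl-5-methyl-5,6,7,8-tetrahydronaphthalene-2-carboxylate, via cyclohexadiene cycloadduct 31 (not isolated)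
Conditions: toluene (5 mM), BHT (cat.), 90 °C; then Et3N (cat.), rt
Reagents that add atoms: none
Why: Proposed new method: On heating, the electron-rich terminus C8a of the vinylogous ketene acetal bonds to the β-carbon C4a of the ynal and C6 bonds to C5 in a concerted but asynchronous normal-demand (4+2) cycloaddition, and cycloadduct 31, a 1,4-cyclohexadiene with a mixed ketal at C6 and an acidified hydrogen at C8a, aromatises by vinylogous 1,4-elimination of benzyl alcohol. The closest known reaction type is the intermolecular Diels–Alder reaction of 1-alkoxy-1-silyloxybuta-1,3-dienes with ynones, ynals and alkynoates followed by loss of alcohol, together with type 1 intramolecular Diels–Alder reactions of dienes tethered to activated alkynes; what is new is the malonate-derived diene with an ester on C7 and its intramolecular use. The carbocycle (C1–C4, C4a, C8a) closes through the four-atom tether as the six-membered bridging ring (6-exo-dig at C4a in a stepwise picture), and the arene ring closes as the six-membered cycloaddition ring itself through C5–C6. No lasting stereocentre is made, because C8a and C6 of 31 are erased on aromatisation and C1, C4, C11 and C15 are spectators. The step needs regioselectivity and chemoselectivity: the tether allows only C8a→C4a, the polarity of donor diene and acceptor alkyne agrees with it, the E geometry at C8a=C8 lets the termini meet, and high dilution disfavours intermolecular addition to the formyl group. Loss of silanol or of the silyl group instead of benzyl alcohol would only give the C6 benzyl ether or the free phenol, both of which still lead to 36.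

Step 20
Reactants: 32 aryl silyl ether
Product: 33 benzyl (5R,8S)-8-[(2S,6S)-1-(acetyloxy)-7-(benzyloxy)-6-methylheptan-2-yl]-4-formyl-3-hydroxy-5-methyl-5,6,7,8-tetrahydronaphthalene-2-carboxylate
Conditions: Bu4NF, AcOH (1:1), THF, 0 °C
Reagents that add atoms: none
Why: Buffered fluoride cleaves the aryl silyl ether flanked by two carbonyl groups quickly, and the buffer keeps the acetate and the benzyl ester intact.

Step 21
Reactants: 33 salicylaldehyde
Product: 35 benzyl (5R,8S)-8-[(2S,6S)-1-(acetyloxy)-7-(benzyloxy)-6-methylheptan-2-yl]-3,4-dihydroxy-5-methyl-5,6,7,8-tetrahydronaphthalene-2-carboxylate, via aryl formate 34 (not isolated)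
Conditions: mCPBA (1.1 equiv), CH2Cl2, 0 °C → rt; then MeOH, Et3N (cat.), 0 °C, argon
Reagents that add atoms: 3-chloroperoxybenzoic acid, OOC(=O)c1cccc(Cl)c1
Why: In this Dakin-type Baeyer–Villiger oxidation the peracid adds to the formyl group, the aryl carbon C5 (ortho hydroxyl, ortho alkyl) migrates to oxygen, and the very labile aryl formate is methanolysed under conditions that a primary acetate survives, which basic hydrogen peroxide would not allow.

Step 22
Reactants: 35 catechol benzyl ester
Product: 36 (5R,8S)-8-[(2S,6S)-1-(acetyloxy)-7-hydroxy-6-methylheptan-2-yl]-3,4-dihydroxy-5-methyl-5,6,7,8-tetrahydronaphthalene-2-carboxylic acid (target, CNP0191669.1)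
Conditions: H2 (1 atm), 10% Pd/C, EtOAc–EtOH, rt
Reagents that add atoms: none
Why: Hydrogenolysis removes the C19 benzyl ester and the C16 benzyl ether in one neutral operation that touches neither the acetate, the catechol nor any stereocentre.

Compound list
1 | (R)-citronellal, (3R)-3,7-dimethyloct-6-enal | CC(C)=CCC[C@@H](C)CC=O | starting material
2 | (6R)-8,8-dibromo-2,6-dimethyloct-2-ene | CC(C)=CCC[C@@H](C)CC(Br)Br | intermediate
3 | lithium (3R)-3,7-dimethyloct-6-en-1-yn-1-ide | CC(C)=CCC[C@@H](C)C#C[Li] | intermediate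
4 | (3R)-3,7-dimethyloct-6-en-1-yne | CC(C)=CCC[C@@H](C)C#C | intermediate
5 | triethyl orthoformate | CCOC(OCC)OCC | starting material
6 | [(3R)-3,7-dimethyloct-6-en-1-yn-1-yl]magnesium bromide | CC(C)=CCC[C@@H](C)C#C[Mg]Br | intermediate
7 | (4R)-1,1-diethoxy-4,8-dimethylnon-7-en-2-yne | CC(C)=CCC[C@@H](C)C#CC(OCC)OCC | intermediate
8 | (4R)-7,7-diethoxy-4-methylhept-5-ynal | O=CCC[C@@H](C)C#CC(OCC)OCC | intermediate
9 | dimethyl (2-oxopropyl)phosphonate | COP(=O)(CC(C)=O)OC | starting material
10 | (3E,7R)-10,10-diethoxy-7-methyldec-3-en-8-yn-2-one | CC(=O)/C=C/CC[C@@H](C)C#CC(OCC)OCC | intermediate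
11 | (2S,3E,7R)-10,10-diethoxy-7-methyldec-3-en-8-yn-2-ol | C[C@H](O)/C=C/CC[C@@H](C)C#CC(OCC)OCC | intermediate
12 | (2R)-3-bromo-2-methylpropan-1-ol | BrC[C@H](C)CO | starting material
13 | {[(2R)-3-bromo-2-methylpropoxy]methyl}benzene | BrC[C@H](C)COCc1ccccc1 | intermediate
14 | pent-4-en-1-ylmagnesium bromide | C=CCCC[Mg]Br | starting material
15 | ({[(2S)-2-methyloct-7-en-1-yl]oxy}methyl)benzene | C=CCCCC[C@H](C)COCc1ccccc1 | intermediate
16 | (6S)-7-(benzyloxy)-6-methylheptanoic acid | OC(=O)CCCC[C@H](C)COCc1ccccc1 | intermediate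
17 | (2S,3E,7R)-10,10-diethoxy-7-methyldec-3-en-8-yn-2-yl (6S)-7-(benzyloxy)-6-methylheptanoate | C[C@H](OC(=O)CCCC[C@H](C)COCc1ccccc1)/C=C/CC[C@@H](C)C#CC(OCC)OCC | intermediate
18 | (Z)-TBS ketene acetal of 17 (C12 cis to OSi) | C[C@H](O/C(O[Si](C)(C)C(C)(C)C)=C/CCC[C@H](C)COCc1ccccc1)/C=C/CC[C@@H](C)C#CC(OCC)OCC | intermediate
19 | TBS ester of 20 | CC(C)(C)[Si](C)(C)OC(=O)[C@@H](CCC[C@H](C)COCc1ccccc1)[C@@H](/C=C/C)CC[C@@H](C)C#CC(OCC)OCC | intermediate
20 | (2S,3R,6R)-2-[(4S)-5-(benzyloxy)-4-methylpentyl]-9,9-diethoxy-6-methyl-3-[(1E)-prop-1-enyl]non-7-ynoic acid | OC(=O)[C@@H](CCC[C@H](C)COCc1ccccc1)[C@@H](/C=C/C)CC[C@@H](C)C#CC(OCC)OCC | intermediate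
21 | (2S,3R,6R)-2-[(4S)-5-(benzyloxy)-4-methylpentyl]-9,9-diethoxy-6-methyl-3-[(1E)-prop-1-enyl]non-7-yn-1-ol | OC[C@@H](CCC[C@H](C)COCc1ccccc1)[C@@H](/C=C/C)CC[C@@H](C)C#CC(OCC)OCC | intermediate
22 | acetate of 21 | CC(=O)OC[C@@H](CCC[C@H](C)COCc1ccccc1)[C@@H](/C=C/C)CC[C@@H](C)C#CC(OCC)OCC | intermediate
23 | (2S,3S,6R)-2-[(4S)-5-(benzyloxy)-4-methylpentyl]-9,9-diethoxy-3-formyl-6-methylnon-7-yn-1-yl acetate | CC(=O)OC[C@@H](CCC[C@H](C)COCc1ccccc1)[C@@H](C=O)CC[C@@H](C)C#CC(OCC)OCC | intermediate
24 | (methoxymethyl)triphenylphosphonium chloride | [Cl-].COC[P+](c1ccccc1)(c1ccccc1)c1ccccc1 | starting material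
25 | (2S,3S,6R)-2-[(4S)-5-(benzyloxy)-4-methylpentyl]-9,9-diethoxy-3-(2-methoxyethenyl)-6-methylnon-7-yn-1-yl acetate (E/Z mixture) | CC(=O)OC[C@@H](CCC[C@H](C)COCc1ccccc1)[C@@H](C=COC)CC[C@@H](C)C#CC(OCC)OCC | intermediate
26 | (2S,3R,6R)-2-[(4S)-5-(benzyloxy)-4-methylpentyl]-9,9-diethoxy-6-methyl-3-(2-oxoethyl)non-7-yn-1-yl acetate | CC(=O)OC[C@@H](CCC[C@H](C)COCc1ccccc1)[C@@H](CC=O)CC[C@@H](C)C#CC(OCC)OCC | intermediate
27 | dibenzyl malonate | O=C(CC(=O)OCc1ccccc1)OCc1ccccc1 | starting material
28 | dibenzyl 2-{(3R,6R)-3-[(2S,6S)-1-(acetyloxy)-7-(benzyloxy)-6-methylheptan-2-yl]-9,9-diethoxy-6-methylnon-7-yn-1-ylidene}propanedioate | CC(=O)OC[C@@H](CCC[C@H](C)COCc1ccccc1)[C@@H](CC=C(C(=O)OCc1ccccc1)C(=O)OCc1ccccc1)CC[C@@H](C)C#CC(OCC)OCC | intermediate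
29 | dibenzyl 2-{(3R,6R)-3-[(2S,6S)-1-(acetyloxy)-7-(benzyloxy)-6-methylheptan-2-yl]-6-methyl-9-oxonon-7-yn-1-ylidene}propanedioate | CC(=O)OC[C@@H](CCC[C@H](C)COCc1ccccc1)[C@@H](CC=C(C(=O)OCc1ccccc1)C(=O)OCc1ccccc1)CC[C@@H](C)C#CC=O | intermediate
30 | key-step precursor, benzyl (3E,5R,8R)-5-[(2S,6S)-1-(acetyloxy)-7-(benzyloxy)-6-methylheptan-2-yl]-2-{(benzyloxy)[(tert-butyldimethylsilyl)oxy]methylidene}-8-methyl-11-oxoundec-3-en-9-ynoate | CC(=O)OC[C@@H](CCC[C@H](C)COCc1ccccc1)[C@@H](/C=C/C(C(=O)OCc1ccccc1)=C(OCc1ccccc1)O[Si](C)(C)C(C)(C)C)CC[C@@H](C)C#CC=O | intermediate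
31 | bicyclic 1,4-cyclohexadiene cycloadduct (C6 mixed ketal, C8a–H; C6 and C8a undefined) | CC(=O)OC[C@@H](CCC[C@H](C)COCc1ccccc1)[C@@H]1CC[C@@H](C)C2=C(C=O)C(OCc3ccccc3)(O[Si](C)(C)C(C)(C)C)C(C(=O)OCc3ccccc3)=CC12 | intermediate
32 | key-step product, benzyl (5R,8S)-8-[(2S,6S)-1-(acetyloxy)-7-(benzyloxy)-6-methylheptan-2-yl]-3-[(tert-butyldimethylsilyl)oxy]-4-formyl-5-methyl-5,6,7,8-tetrahydronaphthalene-2-carboxylate | CC(=O)OC[C@@H](CCC[C@H](C)COCc3ccccc3)[C@@H]1CC[C@@H](C)c2c1cc(C(=O)OCc3ccccc3)c(O[Si](C)(C)C(C)(C)C)c2C=O | intermediate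
33 | benzyl (5R,8S)-8-[(2S,6S)-1-(acetyloxy)-7-(benzyloxy)-6-methylheptan-2-yl]-4-formyl-3-hydroxy-5-methyl-5,6,7,8-tetrahydronaphthalene-2-carboxylate | CC(=O)OC[C@@H](CCC[C@H](C)COCc3ccccc3)[C@@H]1CC[C@@H](C)c2c1cc(C(=O)OCc3ccccc3)c(O)c2C=O | intermediate
34 | 4-(formyloxy) analogue of 35 (aryl formate at C5) | CC(=O)OC[C@@H](CCC[C@H](C)COCc3ccccc3)[C@@H]1CC[C@@H](C)c2c1cc(C(=O)OCc3ccccc3)c(O)c2OC=O | intermediate
35 | benzyl (5R,8S)-8-[(2S,6S)-1-(acetyloxy)-7-(benzyloxy)-6-methylheptan-2-yl]-3,4-dihydroxy-5-methyl-5,6,7,8-tetrahydronaphthalene-2-carboxylate | CC(=O)OC[C@@H](CCC[C@H](C)COCc3ccccc3)[C@@H]1CC[C@@H](C)c2c1cc(C(=O)OCc3ccccc3)c(O)c2O | intermediate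
36 | (5R,8S)-8-[(2S,6S)-1-(acetyloxy)-7-hydroxy-6-methylheptan-2-yl]-3,4-dihydroxy-5-methyl-5,6,7,8-tetrahydronaphthalene-2-carboxylic acid | CC(=O)OC[C@@H](CCC[C@H](C)CO)[C@@H]1CC[C@@H](C)c2c1cc(C(=O)O)c(O)c2O | target

Total step count: 22. Longest linear sequence: 19 (steps 1–6 and 10–22).

Steps most likely to fail

1. **Step 19 (new method).**
   - What may go wrong: The ester on C7 lowers the energy of the diene, and one oxygen substituent on C6 must point inward in the s-cis conformer, so the cycloaddition may be too slow. Desilylation back to the malonate, oligomerisation of the ynal, or loss of configuration at C4 through γ-deprotonation could then take over.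
   - Fallback (known chemistry): a Michael–Dieckmann annulation in the manner of the Staunton–Weinreb and Hauser annulations. It sets out from 29 and comes back at 33. Without any silylation, DBU in MeCN at 0 °C removes a C8a proton. The malonate-stabilised dienolate adds through C8a to C4a (6-exo-dig vinylogous Michael addition) to give the monocyclic Michael adduct F1. Further DBU with gentle warming (or LiN(SiMe3)2 at −78 °C) deprotonates C8a again. C5 of the extended enolate then attacks the ester carbonyl C6, benzyl oxide leaves, and tautomerisation gives phenol 33.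

2. **Step 18.**
   - What may go wrong: The silyl triflate may promote intermolecular aldol-type addition of the new ketene acetal to the free formyl group. The amine may add to the ynal. Enolisation may stay incomplete.
   - Fallback: it sets out from 28 and comes back at 32, and it keeps the aldehyde masked while the diene is made. TBSOTf and Et3N in CH2Cl2 at 0 °C convert 28 into the dienyl ketene acetal with intact alkynyl acetal F2. Catalytic TMSOTf at −78 °C then ionises the propargylic acetal to an alkynyl oxocarbenium ion. This ion undergoes an ionic Diels–Alder reaction across the same atoms (C8a to C4a, C6 to C5) and, after loss of benzyl alcohol, gives the aryl diethyl acetal F3. PPTS in wet acetone releases the aldehyde 32.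

3. **Step 15.**
   - What may go wrong: The α-branched aldehyde may epimerise at C1 under the basic ylide. The acetate may be cleaved. The alkynyl acetal may be partly hydrolysed during enol ether cleavage.
   - Fallback: it sets out from 23 and comes back at 26. It introduces C8 as a methylene group and oxidises it afterwards, with no strong base and no acid. Non-basic, aldehyde-selective methylenation (CH2I2, Zn, Ti(OiPr)4, THF) gives the vinyl compound F4. 9-BBN hydroborates the terminal alkene in preference to the hindered internal alkyne, and NaBO3·4H2O then gives the primary alcohol F5. Dess–Martin periodinane with NaHCO3 gives 26.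

Further compounds
F1 | step 19 | monocyclic Michael adduct, dibenzyl 2-{[6-(side chain)-3-methyl-2-(2-oxoethylidene)cyclohexyl]methylidene}propanedioate (C8a and C4a=C5 geometry undefined) | CC(=O)OC[C@@H](CCC[C@H](C)COCc3ccccc3)[C@@H]1CC[C@@H](C)C(=CC=O)C1C=C(C(=O)OCc3ccccc3)C(=O)OCc3ccccc3
F2 | step 18 | dienyl silyl ketene acetal with alkynyl diethyl acetal | CC(=O)OC[C@@H](CCC[C@H](C)COCc1ccccc1)[C@@H](/C=C/C(C(=O)OCc1ccccc1)=C(OCc1ccccc1)O[Si](C)(C)C(C)(C)C)CC[C@@H](C)C#CC(OCC)OCC
F3 | step 18 | aryl diethyl acetal of 32 | CC(=O)OC[C@@H](CCC[C@H](C)COCc3ccccc3)[C@@H]1CC[C@@H](C)c2c1cc(C(=O)OCc3ccccc3)c(O[Si](C)(C)C(C)(C)C)c2C(OCC)OCC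
F4 | step 15 | vinyl compound, 3-ethenyl analogue of 23 | CC(=O)OC[C@@H](CCC[C@H](C)COCc1ccccc1)[C@@H](C=C)CC[C@@H](C)C#CC(OCC)OCC
F5 | step 15 | primary alcohol, 3-(2-hydroxyethyl) analogue of 26 | CC(=O)OC[C@@H](CCC[C@H](C)COCc1ccccc1)[C@@H](CCO)CC[C@@H](C)C#CC(OCC)OCC
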